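**Design of a synthesis of 2,5,6-tribromo-1-methylgramine (10)**

Compound numbers: 1 6-bromoisatin; 2 6-bromo-1-methylisatin; 3 its 3-hydrazone; 4 6-bromo-1-methyloxindole; 5 5,6-dibromo-1-methyloxindole; 6 N,N-dimethylformamide; 7 bromomethyleneiminium salt; 8 3-(dimethylaminomethylidene)oxindole; 9 2-bromoindol-3-yl iminium bromide; 10 target.

## The problem

Target 10 is a flat, fully aromatic indole with no stereocenter, so nothing has to be controlled stereochemically and the task is one of regiochemistry and functional-group tolerance. Five substituents must be placed without ambiguity: methyl on N1, bromine on C2, the dimethylaminomethyl group on C3, and two neighbouring bromines on C5 and C6 of the benzene ring. The 5,6-pattern cannot be written onto a finished indole, because electrophiles attack the pyrrole ring first and then choose poorly among C4 to C7. The C2 bromide, between N1 and C3, is the most reactive of the three C–Br bonds toward zerovalent metals and organolithium reagents, and all three exclude hydrogenolysis, dissolving metals and palladium chemistry late in the route. The gramine side chain is a benzylic-type tertiary amine that loses dimethylamine by elimination–addition when quaternised or heated with acid and is attacked by electrophilic bromine, so it should be formed last. The enabling feature is that C2, bonded to N1 and to bromine, stands at the oxidation level of the lactam carbonyl of an oxindole, and the C3–CH2–NMe2 unit is dimethylformamide with carbon and nitrogen still joined. An oxindole with a nucleophilic C3 methylene can therefore receive the C2 bromide and the whole side chain from one reagent pair.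

## Retrosynthesis

**10 from 9.** The last bond cut is the C–H bond at the side-chain carbon, which leads back to iminium bromide 9. The neighbouring cuts, CH2–N (amine plus a 3-formyl or 3-halomethyl indole) and C3–CH2 (Mannich reaction on a 3-unsubstituted 2-bromoindole), either split the C–N bond that 9 already contains or pass through an acid-sensitive 2-bromoindole. Compound 9 is no smaller than 10, but it is the direct outcome of the key step. The forward reaction must add hydride to the iminium carbon before water reaches it and must leave three C–Br bonds alone.

**9 from 5 and 6.** Two bonds are cut at once: the exocyclic C3–CH bond and the C2–Br bond. This removes all functionality at C2 and C3 and leaves lactam 5 and dimethylformamide 6. The forward reaction passes through bromoiminium salt 7 and vinylogous amide 8. It needs carbon attack at C3 before the lactam oxygen is activated, and replacement of that oxygen by bromide with aromatisation of the pyrrole ring. Separate C2 bromination and C3 aminomethylation of an indole would take two operations on a sensitive intermediate.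

**5 from 4.** The C5–Br bond is cut. C5 is para to the lactam nitrogen, the normal site of electrophilic substitution in oxindoles, whereas C6 is meta to nitrogen and cannot be reached this way, so the C6 bromine must come with the starting material. Closing the lactam ring on an already dibrominated N-aryl chloroacetamide by Friedel–Crafts alkylation was weighed and set aside. It would need AlCl3 at melt temperature on a ring deactivated by two bromines, with two possible ortho positions and a risk of bromine migration. The forward reaction must brominate once, at C5, and not at C7 or at the enolisable C3.

**4 from 2.** The C3 methylene is traced to the C3 ketone of isatin 2, through hydrazone 3. The reason lies in the N-methyl group: an N–H oxindole also alkylates at C3, whereas an isatin has no enolisable carbon and methylates cleanly on nitrogen. The forward deoxygenation must spare the aryl bromide and the lactam.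

**2 from 1.** The N–CH3 bond is cut, leading to commercial 6-bromoisatin 1, which brings the benzene ring, the lactam ring and the C6 bromine.

## Roads not taken

**Alternative 1:** Ring A would be built by a [2+2+2] cocyclisation. The cut removes C3a–C7a, C4–C5 and C6–C7. In the forward step CpCo(CO)2, a complex of monovalent cobalt, would join N-(but-3-yn-1-yl)-N-ethynyl-4-methylbenzenesulfonamide A1 with bis(trimethylsilyl)acetylene A2 to give 1-(4-methylphenylsulfonyl)-5,6-bis(trimethylsilyl)indoline A3.
- Merit: the two silyl groups mark C5 and C6 by construction, so the bromine pattern would not depend on any electrophilic-substitution selectivity. This is better than the chosen plan, which relies on nitrogen to direct bromine to C5.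
- Weak points: the step spends an organometallic cyclisation on a benzene ring that can be bought, and A3 has nothing at C2 or C3, the wrong oxidation level in the five-membered ring and a sulfonyl group on nitrogen. Two ipso-bromodesilylations (the second slowed by the first bromine, with protodesilylation competing), dehydrogenation, desulfonylation, N-methylation, C2 bromination and C3 aminomethylation would follow, and A1 needs a terminal ynamide synthesis.
- Comparison: the chosen plan sets five steps with common reagents against this long tail, and its C5 selectivity rests on the well-established para direction in oxindoles.

**Alternative 2:** The pyrrole ring would be closed by a Larock heteroannulation, cutting C3–C3a and N1–C2. 4,5-Dibromo-2-iodo-N-methylaniline A4 and N,N-dimethyl-3-(trimethylsilyl)prop-2-yn-1-amine A5 would react with Pd(OAc)2, LiCl and K2CO3 to give 1-[5,6-dibromo-1-methyl-2-(trimethylsilyl)-1H-indol-3-yl]-N,N-dimethylmethanamine A6. Ipso-bromodesilylation at C2 would then give 10.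
- Merit: this is the most convergent road and probably one step shorter than the chosen one. The silyl group goes to C2 and the side chain to C3 for steric reasons, and only one step follows the annulation.
- Weak points: zerovalent palladium must insert only into the C–I bond of A4 and must then ignore the two aryl bromides of A4 and A6 for the whole of a hot reaction. The free tertiary amine of A5 can bind the metal. The final bromodesilylation exposes the finished gramine side chain to an electrophilic bromine source, which the target tolerates least.
- Comparison: the chosen plan is metal-free throughout, never has to distinguish between halogens, and installs the C2 bromide before the amine exists. These are set against the shorter sequence of Alternative 2.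

**Alternative 3:** The N1–C2 bond would be cut. 4,5-Dibromo-2-(2,2-dibromoethenyl)-N-methylaniline A7 would close with CuI, K3PO4 and a diamine ligand, retaining one vinylic bromine, to give 2,5,6-tribromo-1-methyl-1H-indole A8. A Mannich reaction with formaldehyde and dimethylamine at C3 would finish.
- Merit: the C2 bromide comes out of the ring closure, both ring bromines are fixed by the starting material, and the one-step Mannich end-game is as short as the hydride quench of the chosen plan.
- Weak points: A7 needs an ortho-aminobenzaldehyde with the 4,5-dibromo pattern, a dibromo-olefination, and handling of an amine beside four C–Br bonds, which makes the sequence longer. The monovalent copper catalyst must stop after one C–N bond although A8 still has a reactive C2 bromide and two aryl bromides. A8 is an acid-sensitive 2-bromoindole, deactivated toward the Mannich step by three bromines.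
- Comparison: A8 should also be available from 5 in one step with POBr3, so this ring closure offers nothing the oxindole does not already provide. The chosen plan adds the side chain in the same operation as the C2 bromide.

Key step: step 4

## Route

Assumption on the chemistry: salt 9 is written as its bromide. The crude salt may carry dibromophosphate as part of its counter-anion, which does not affect the hydride reduction. The C=N geometry of 3 and the C=C geometry of 8 are not fixed and are lost in the following transformation.

Step 1
Reactants: 1 6-bromoisatin (6-bromo-1H-indole-2,3-dione)
Product: 2 6-bromo-1-methylindoline-2,3-dione
Conditions: MeI, K2CO3, MeCN, rt to 40 °C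
Reagents that add atoms: iodomethane, CI
Why: N-alkylation of the acidic isatin N–H through its potassium salt; isatin has no enolisable carbon, so C-methylation cannot compete, which is why the methyl group is introduced here and not at the oxindole stage.

Step 2
Reactants: 2 6-bromo-1-methylindoline-2,3-dione
Product: 4 6-bromo-1-methylindolin-2-one, via isatin hydrazone 3 (not isolated)
Conditions: N2H4·H2O (excess, neat), 125 °C; then aq. HCl, rt
Reagents that add atoms: none
Why: Wolff–Kishner reduction: the ketone at C3, the more electrophilic carbonyl, condenses with hydrazine to hydrazone 3, which loses N2 in the hot basic medium to leave the C3 methylene. No metal or hydride is present, so the aryl bromide should survive, and the acid work-up should reclose any lactam opened by hydrazine.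

Step 3
Reactants: 4 6-bromo-1-methylindolin-2-one
Product: 5 5,6-dibromo-1-methylindolin-2-one
Conditions: NBS (1.05 equiv), MeCN, 0 °C to rt, dark
Reagents that add atoms: N-bromosuccinimide, O=C1CCC(=O)N1Br
Why: Electrophilic aromatic bromination: the lactam nitrogen directs para to C5 and the C6 bromine directs ortho to the same carbon, while C7 is crowded between the N-methyl group and the C6 bromine. One equivalent of NBS in a polar solvent in the dark should keep radical and enol bromination at C3 in the background.

Step 4
Reactants: 5 5,6-dibromo-1-methylindolin-2-one; 6 N,N-dimethylformamide
Product: 9 N-[(2,5,6-tribromo-1-methyl-1H-indol-3-yl)methylidene]-N-methylmethanaminium bromide, via bromomethyleneiminium dibromophosphate 7 (not isolated), via 3-(dimethylaminomethylidene)oxindole 8 (not isolated)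
Conditions: POBr3 (2.5 equiv), DMF (3 equiv), CH2Cl2, 0 °C, then 5, 0 °C to reflux; dry Et2O, filtration under argon
Reagents that add atoms: phosphorus oxybromide, O=P(Br)(Br)Br
Why: Dimethylformamide and POBr3 first give the bromomethyleneiminium salt 7. The enol of 5 attacks 7 through C3 and loss of HBr gives the vinylogous amide 8, which forms the only new skeletal bond, the exocyclic C3–CH bond. A second equivalent of POBr3 phosphorylates the lactam oxygen of 8, bromide adds to the now amidinium-like C2 and dibromophosphate leaves, so that the C2–Br bond forms by addition–elimination and the pyrrole ring becomes aromatic. The closest known reaction is the Vilsmeier–Haack haloformylation of oxindoles to 2-haloindole-3-carbaldehydes, of which 9 is the intermediate before hydrolysis. No ring is closed and no stereocenter is formed. The step needs carbon attack at C3 before oxygen activation; the acidity of the C3 methylene between the arene and the lactam carbonyl and the preforming of 7 before 5 is added should secure this. The ring bromines are inert to these metal-free electrophilic conditions and deactivate the benzene ring against stray formylation. Exclusion of water and precipitation with dry ether should preserve the iminium C=N bond for the next step.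

Step 5
Reactants: 9 N-[(2,5,6-tribromo-1-methyl-1H-indol-3-yl)methylidene]-N-methylmethanaminium bromide
Product: 10 1-(2,5,6-tribromo-1-methyl-1H-indol-3-yl)-N,N-dimethylmethanamine (2,5,6-tribromo-1-methylgramine)
Conditions: NaBH4 (excess), dry MeOH–THF, −10 °C to rt; aq. NaHCO3 work-up
Reagents that add atoms: none
Why: Hydride reduction of an iminium ion to the tertiary amine, the second half of a reductive amination. Attack at the exocyclic iminium carbon keeps the indole aromatic and is therefore preferred over attack at C2, and NaBH4 does not reduce C–Br bonds. The cold, basic work-up should spare the gramine from loss of dimethylamine.

## Compound list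

1 | 6-bromoisatin (6-bromo-1H-indole-2,3-dione) | O=C1Nc2cc(Br)ccc2C1=O | starting material
2 | 6-bromo-1-methylindoline-2,3-dione | CN1C(=O)C(=O)c2ccc(Br)cc21 | intermediate
3 | 6-bromo-3-hydrazinylidene-1-methylindolin-2-one (C=N geometry not fixed, not isolated) | CN1C(=O)C(=NN)c2ccc(Br)cc21 | intermediate
4 | 6-bromo-1-methylindolin-2-one | CN1C(=O)Cc2ccc(Br)cc21 | intermediate
5 | 5,6-dibromo-1-methylindolin-2-one | CN1C(=O)Cc2cc(Br)c(Br)cc21 | intermediate
6 | N,N-dimethylformamide | CN(C)C=O | starting material
7 | N-(bromomethylidene)-N-methylmethanaminium phosphorodibromidate (not isolated) | C[N+](C)=CBr.[O-]P(=O)(Br)Br | intermediate
8 | 5,6-dibromo-3-[(dimethylamino)methylidene]-1-methylindolin-2-one (C=C geometry not fixed, not isolated) | CN(C)C=C1C(=O)N(C)c2cc(Br)c(Br)cc21 | intermediate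
9 | N-[(2,5,6-tribromo-1-methyl-1H-indol-3-yl)methylidene]-N-methylmethanaminium bromide | C[N+](C)=Cc1c(Br)n(C)c2cc(Br)c(Br)cc12.[Br-] | intermediate
10 | 1-(2,5,6-tribromo-1-methyl-1H-indol-3-yl)-N,N-dimethylmethanamine (2,5,6-tribromo-1-methylgramine) | CN(C)Cc1c(Br)n(C)c2cc(Br)c(Br)cc12 | target

## Step count and risks

Total step count: 5. Longest linear sequence: 5 steps, from 1 to 10; dimethylformamide 6 enters at step 4.

**Step 4 (key step).** The most likely failure is premature hydrolysis of the iminium ion during isolation, because the salt precipitates together with hygroscopic phosphorus acid residues. The second risk is activation of the lactam oxygen running ahead of C-formylation, since the two ring bromines make the enol less nucleophilic; material would then be diverted into slow formylation of a deactivated 2-bromoindole. The fallback sets out from 5 and comes back at 9, dividing the haloformylation into two operations. Compound 5 is condensed with N,N-dimethylformamide dimethyl acetal in toluene at 90 °C, which forms the C3–CH bond under neutral conditions and gives the vinylogous amide 8, here isolated by crystallisation. Treatment of 8 with oxalyl bromide in CH2Cl2 at 0 °C then acylates the lactam oxygen and delivers bromide to C2. Only gases are released, so evaporation should leave 9 as the bromide, free of phosphorus. This fallback makes no compound beyond those of the list (entry F0).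

**Step 3.** The most likely failure is bromination at the enolisable C3 position, or a second bromination, competing with substitution at C5, because the C6 bromine slows the ring reaction. The fallback sets out from 2 and comes back at 5, moving the bromination to the isatin stage, where C3 is a ketone and cannot enolise. Compound 2 is brominated with Br2 in acetic acid at 80 °C, para to nitrogen, to give 5,6-dibromo-1-methylindoline-2,3-dione F1. F1 is then reduced with hydrazine hydrate as in step 2, through 5,6-dibromo-3-hydrazinylidene-1-methylindolin-2-one F2, to 5.

**Step 5.** The most likely failure is hydrolysis of the iminium ion by adventitious water or acid residues before hydride delivery, which after reduction would leave the side chain at the alcohol level. Solvolytic displacement of the activated C2 bromide by methoxide is a lesser risk. The fallback sets out from 9 and comes back at 10, accepting the hydrolysis and rebuilding the C–N bond. Salt 9 is hydrolysed with ice-water and NaHCO3 to 2,5,6-tribromo-1-methyl-1H-indole-3-carbaldehyde F3, a neutral compound that can be purified and is far less activated at C2 than the cation. Reductive amination of F3 with dimethylamine and Ti(OiPr)4 in THF, followed by NaBH4, gives 10.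

## Further compounds

F0 | step 4 | none | none
F1 | step 3 | 5,6-dibromo-1-methylindoline-2,3-dione | CN1C(=O)C(=O)c2cc(Br)c(Br)cc21
F2 | step 3 | 5,6-dibromo-3-hydrazinylidene-1-methylindolin-2-one | CN1C(=O)C(=NN)c2cc(Br)c(Br)cc21
F3 | step 5 | 2,5,6-tribromo-1-methyl-1H-indole-3-carbaldehyde | O=Cc1c(Br)n(C)c2cc(Br)c(Br)cc12
A1 | alternative 1 | N-(but-3-yn-1-yl)-N-ethynyl-4-methylbenzenesulfonamide | Cc1ccc(cc1)S(=O)(=O)N(C#C)CCC#C
A2 | alternative 1 | bis(trimethylsilyl)acetylene | C[Si](C)(C)C#C[Si](C)(C)C
A3 | alternative 1 | 1-(4-methylphenylsulfonyl)-5,6-bis(trimethylsilyl)indoline | Cc1ccc(cc1)S(=O)(=O)N1CCc2cc([Si](C)(C)C)c([Si](C)(C)C)cc21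
A4 | alternative 2 | 4,5-dibromo-2-iodo-N-methylaniline | CNc1cc(Br)c(Br)cc1I
A5 | alternative 2 | N,N-dimethyl-3-(trimethylsilyl)prop-2-yn-1-amine | CN(C)CC#C[Si](C)(C)C
A6 | alternative 2 | 1-[5,6-dibromo-1-methyl-2-(trimethylsilyl)-1H-indol-3-yl]-N,N-dimethylmethanamine | CN(C)Cc1c([Si](C)(C)C)n(C)c2cc(Br)c(Br)cc12
A7 | alternative 3 | 4,5-dibromo-2-(2,2-dibromoethenyl)-N-methylaniline | CNc1cc(Br)c(Br)cc1C=C(Br)Br
A8 | alternative 3 | 2,5,6-tribromo-1-methyl-1H-indole | Cn1c(Br)cc2cc(Br)c(Br)cc21
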